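**Retrosynthetic overview**

1. The strategy rests on C6. It is the allylic carbinol carbon bonded to vinyl carbon C5 of the ten-membered ring (C1–C10) and also the alkoxy carbon of the γ-lactone (O–C6–C7–C11–C12), so one C6 alkoxide can close both rings.
2. Target 39 ⇐ lactone core 31 by C8 desilylation, Yamaguchi acylation with silyl-protected (E)-4-hydroxytiglic acid 36, and desilylation.
3. 31 ⇐ open-chain (Z)-alkenyl iodide aldehyde methyl ester 28. Ni/Cr coupling forms C5–C6 (carbocycle first), then the C6 alkoxide attacks the C12 ester (lactone second), in one flask.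
4. 28 ⇐ Evans syn-aldol (C7–C8) of imide 22, made from (S)-methylsuccinic acid (C11), with β,γ-unsaturated aldehyde 16.
5. 16 ⇐ anti-carbomagnesiation–iodination of propargyl alcohol (C3–C4, C5–I) with a homoallyl Grignard reagent from 4-methyl-5,6-dihydro-2H-pyran-2-one (Z C1=C10).

Key step: step 17

Remark: germacrane numbering is used (ring C1–C10; C11–C13 in the lactone branch; C14 the methyl on C10; C15 the CH2O on C4). The target SMILES is read as 6R,7R,8S,11S with C1=C10 Z and C4=C5 Z by CIP (C3 and C6 trans across C4=C5). The aldol sets C8 with the required configuration, so no inversion at C8 is planned. Compounds 33 and 34 are taken as commercial.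

**Route**

Step 1
Reactants: 1 4-methyl-5,6-dihydro-2H-pyran-2-one
Product: 2 4-methyl-5,6-dihydro-2H-pyran-2-ol (lactol)
Conditions: DIBAL-H (1.05 equiv), CH2Cl2, −78 °C; Rochelle salt work-up; used crude
Reagents that add atoms: none
Why: Partial reduction of a lactone, in which the aluminium hemiacetal formed by 1,2-hydride delivery is stable at −78 °C and should release the lactol on work-up without touching the conjugated olefin.

Step 2
Reactants: 2 4-methyl-5,6-dihydro-2H-pyran-2-ol
Product: 4 (3Z)-3-methylhexa-3,5-dien-1-ol, via open-chain hydroxy enal 3 (not isolated)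
Conditions: Ph3PCH3Br (2.5 equiv), KOtBu (2.4 equiv), THF, 0 °C → rt
Reagents that add atoms: methyltriphenylphosphonium bromide, C[P+](c1ccccc1)(c1ccccc1)c1ccccc1.[Br-]
Why: Wittig methylenation of the lactol through its open-chain aldehyde form, in which the ring of 1 has already fixed C2 cis to C9, so the (Z)-trisubstituted olefin should be carried over unchanged.

Step 3
Reactants: 4 (3Z)-3-methylhexa-3,5-dien-1-ol
Product: 5 tert-butyl-dimethyl-[(3Z)-3-methylhexa-3,5-dienoxy]silane
Conditions: TBSCl, imidazole, CH2Cl2, 0 °C → rt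
Reagents that add atoms: tert-butyldimethylsilyl chloride, CC(C)(C)[Si](C)(C)Cl
Why: Silyl ether formation on the primary alcohol, which differentiates O8 from the hydroxyl introduced in the next step.

Step 4
Reactants: 5 tert-butyl-dimethyl-[(3Z)-3-methylhexa-3,5-dienoxy]silane
Product: 7 (3Z)-6-(tert-butyldimethylsilyloxy)-4-methylhex-3-en-1-ol, via B-alkyl-9-BBN 6 (not isolated)
Conditions: 9-BBN (1.2 equiv), THF, 0 °C → rt; then 3 M NaOH, 30% H2O2, 0 °C → rt
Reagents that add atoms: hydrogen peroxide, OO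
Why: Hydroboration–oxidation, in which 9-BBN should add only to the monosubstituted terminus of the diene with boron on the terminal carbon, leaving the trisubstituted olefin untouched.

Step 5
Reactants: 7 (3Z)-6-(tert-butyldimethylsilyloxy)-4-methylhex-3-en-1-ol
Product: 8 (3Z)-6-bromo-1-(tert-butyldimethylsilyloxy)-3-methylhex-3-ene
Conditions: CBr4, PPh3, 2,6-lutidine (0.2 equiv), CH2Cl2, 0 °C
Reagents that add atoms: carbon tetrabromide, BrC(Br)(Br)Br
Why: Appel bromination of a primary alcohol under buffered conditions that spare the TBS ether and the olefin.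

Step 6
Reactants: 8 (3Z)-6-bromo-1-(tert-butyldimethylsilyloxy)-3-methylhex-3-ene; 9 propargyl alcohol
Product: 13 (2Z,5Z)-8-(tert-butyldimethylsilyloxy)-2-(iodomethylidene)-6-methyloct-5-en-1-ol, via homoallyl Grignard reagent 10 (not isolated), via bromomagnesium propargyl alkoxide 11 (not isolated), via alkenylmagnesium chelate 12 (not isolated)
Conditions: 8, Mg, THF, rt → 40 °C; separately 9, MeMgBr (1.0 equiv), Et2O, 0 °C; combine (10, 1.5 equiv), CuI (15 mol %), THF/Et2O, −10 °C → rt; then I2, THF, −30 → 0 °C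
Reagents that add atoms: iodine, II
Why: Copper-catalysed anti-carbomagnesiation of a propargylic alkoxide (Duboudin-type), in which the alkyl group adds to the internal alkyne carbon and magnesium to the terminal carbon inside a five-membered O–Mg chelate, so iodinolysis with retention should place iodine cis to CH2OH (the C4=C5 geometry of the target).

Step 7
Reactants: 13 (2Z,5Z)-8-(tert-butyldimethylsilyloxy)-2-(iodomethylidene)-6-methyloct-5-en-1-ol
Product: 14 tert-butyldiphenylsilyl ether of 13
Conditions: TBDPSCl, imidazole, CH2Cl2, 0 °C → rt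
Reagents that add atoms: tert-butyldiphenylsilyl chloride, CC(C)(C)[Si](Cl)(c1ccccc1)c1ccccc1
Why: Silylation of the primary allylic alcohol with the acid-stable TBDPS group, which has to outlast two later acidic desilylations.

Step 8
Reactants: 14 tert-butyldiphenylsilyl ether of 13
Product: 15 (3Z,7Z)-7-[(tert-butyldiphenylsilyloxy)methyl]-8-iodo-3-methylocta-3,7-dien-1-ol
Conditions: PPTS (0.2 equiv), MeOH/CH2Cl2, rt
Reagents that add atoms: none
Why: Acid-catalysed methanolysis, which should cleave the primary TBS ether well before the bulkier and far more acid-stable TBDPS ether.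

Step 9
Reactants: 15 (3Z,7Z)-7-[(tert-butyldiphenylsilyloxy)methyl]-8-iodo-3-methylocta-3,7-dien-1-ol
Product: 16 (3Z,7Z)-7-[(tert-butyldiphenylsilyloxy)methyl]-8-iodo-3-methylocta-3,7-dienal
Conditions: Dess–Martin periodinane, NaHCO3, CH2Cl2, 0 °C; used at once
Reagents that add atoms: none
Why: Dess–Martin oxidation under buffered, non-basic conditions gives the β,γ-unsaturated aldehyde, which is used immediately so that the C10=C1 olefin does not move into conjugation.

Step 10
Reactants: 17 (S)-methylsuccinic acid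
Product: 18 (S)-methylsuccinic anhydride
Conditions: AcCl, reflux; evaporation
Reagents that add atoms: none
Why: Dehydration of a 1,4-diacid to the five-membered cyclic anhydride, in which the stereocentre is not involved.

Step 11
Reactants: 19 (R)-4-benzyloxazolidin-2-one; 18 (S)-methylsuccinic anhydride
Product: 21 (2S)-4-[(4R)-4-benzyl-2-oxo-1,3-oxazolidin-3-yl]-2-methyl-4-oxobutanoic acid, via lithium oxazolidinide 20 (not isolated)
Conditions: n-BuLi (1.0 equiv), THF, −78 °C; then 18, −78 → −20 °C; 1 M HCl work-up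
Reagents that add atoms: none
Why: N-Acylation of the lithiated oxazolidinone by ring-opening of the anhydride, which should occur mainly at the less hindered carbonyl remote from the methyl branch (the minor regioisomer is removed at this stage) and leaves C11 untouched as the α-carbon of a carboxylate.

Step 12
Reactants: 21 (2S)-4-[(4R)-4-benzyl-2-oxo-1,3-oxazolidin-3-yl]-2-methyl-4-oxobutanoic acid
Product: 22 methyl (2S)-4-[(4R)-4-benzyl-2-oxo-1,3-oxazolidin-3-yl]-2-methyl-4-oxobutanoate
Conditions: TMSCHN2, toluene/MeOH (4:1), 0 °C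
Reagents that add atoms: (trimethylsilyl)diazomethane, C[Si](C)(C)C=[N+]=[N-]
Why: Esterification of the carboxylic acid with (trimethylsilyl)diazomethane under neutral conditions that leave the imide and the α-stereocentre untouched.

Step 13
Reactants: 22 methyl (2S)-4-[(4R)-4-benzyl-2-oxo-1,3-oxazolidin-3-yl]-2-methyl-4-oxobutanoate; 16 (3Z,7Z)-7-[(tert-butyldiphenylsilyloxy)methyl]-8-iodo-3-methylocta-3,7-dienal
Product: 25 methyl (2S,3R,4S,6Z,10Z)-3-[(4R)-4-benzyl-2-oxo-1,3-oxazolidine-3-carbonyl]-10-[(tert-butyldiphenylsilyloxy)methyl]-4-hydroxy-11-iodo-2,6-dimethylundeca-6,10-dienoate, via boron enolate 23 (not isolated), via boron aldolate 24 (not isolated)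
Conditions: 22 (1.3 equiv), Bu2BOTf (1.4 equiv), iPr2NEt (1.5 equiv), CH2Cl2, −78 → 0 °C; 16, −78 → −20 °C; pH 7 buffer, MeOH, 30% H2O2, 0 °C (short); crude product taken on at once
Reagents that add atoms: none
Why: Evans syn-aldol, in which the (Z)-dibutylboron enolate of the imide (enolised selectively over the ester) reacts through a closed Zimmerman–Traxler chair whose enolate face is shielded by the (R)-benzyl auxiliary, which should set C7 (R) and C8 (S) together as the required syn pair while the existing C11 centre lies outside the cyclic transition state.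

Step 14
Reactants: 25 aldol adduct
Product: 26 4-O-triethylsilyl ether of 25
Conditions: TESOTf (1.3 equiv), 2,6-lutidine (2 equiv), CH2Cl2, −78 °C
Reagents that add atoms: triethylsilyl trifluoromethanesulfonate, CC[Si](CC)(CC)OS(=O)(=O)C(F)(F)F
Why: Silylation of the secondary alcohol with a silyl triflate at low temperature, done on the crude aldol so that the free C8 hydroxyl has no time to lactonise onto the C12 ester.

Step 15
Reactants: 26 4-O-triethylsilyl ether of 25
Product: 27 methyl (2S,3R,4S,6Z,10Z)-10-[(tert-butyldiphenylsilyloxy)methyl]-3-(ethylsulfanylcarbonyl)-11-iodo-2,6-dimethyl-4-(triethylsilyloxy)undeca-6,10-dienoate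
Conditions: EtSH (3 equiv), n-BuLi (2 equiv), THF, 0 °C; then 26, 0 °C → rt
Reagents that add atoms: ethanethiol, CCS
Why: Thiolysis of the imide, in which the soft lithium thiolate attacks the exocyclic imide carbonyl and expels the oxazolidinone while being too weakly basic to epimerise C7 or C11 or to attack the methyl ester.

Step 16
Reactants: 27 S-ethyl thioester
Product: 28 methyl (2S,3R,4S,6Z,10Z)-10-[(tert-butyldiphenylsilyloxy)methyl]-3-formyl-11-iodo-2,6-dimethyl-4-(triethylsilyloxy)undeca-6,10-dienoate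
Conditions: DIBAL-H (1.1 equiv), CH2Cl2, −78 °C; MeOH quench at −78 °C, Rochelle salt; used crude
Reagents that add atoms: none
Why: Partial reduction of a thioester with DIBAL, in which the more electrophilic thioester carbonyl gives a hemithioacetal aluminate that is stable at −78 °C, so the aldehyde should be released only on work-up while the α-branched methyl ester survives.

Step 17
Reactants: 28 open-chain (Z)-alkenyl iodide aldehyde methyl ester
Product: 31 (3S,3aS,4S,6Z,10Z,11aR)-10-[(tert-butyldiphenylsilyloxy)methyl]-3,6-dimethyl-4-(triethylsilyloxy)-3a,4,5,8,9,11a-hexahydro-3H-cyclodeca[b]furan-2-one, via alkenylchromium species 29 (not isolated), via chromium alkoxide 30 (not isolated)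
Conditions: CrCl2 (10 equiv), NiCl2 (0.2 equiv), degassed DMSO/THF (3:1), rt, 28 added by syringe pump over 10 h to a final 3 mM; then 40 °C until the hydroxy ester is consumed; aqueous sodium serinate work-up
Reagents that add atoms: none
Why: Nozaki–Hiyama–Kishi reaction in which Ni(0) formed in situ inserts into the C5–I bond with retention of the olefin geometry and passes the alkenyl group to Cr(III), which adds to the C6 aldehyde and closes the ten-membered carbocycle by a 10-exo-trig carbonyl addition (C5–C6); the chromium(III) alkoxide so formed then attacks the C12 methyl ester in a 5-exo-trig acyl substitution with loss of methoxide and closes the γ-lactone. The closest known reaction types are NHK macrocyclisations of alkenyl iodide aldehydes to medium rings and the lactonisation of γ-alkoxy esters formed in chromium-mediated carbonyl additions. The new C6 stereocentre is controlled by C7: with the forming C5–C6 bond gauche to ring atom C8 and anti to the exocyclic C11 branch, the chromium-bound oxygen should lie in the sector between H7 and C11 and the small formyl hydrogen in the crowded sector between C8 and C11, which gives 6R (H6 anti to H7) and places the alkoxide syn-clinal to the C11–C12 bond for a trans-fused lactone. The step needs ring closure to beat intermolecular coupling, which slow addition at high dilution and the chain-bending (Z)-C1=C10 olefin should secure, and it needs attack on the aldehyde only, which the neutral organochromium reagent provides without epimerising C7 or eliminating the C8 silyloxy group.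

Step 18
Reactants: 31 silyl-protected lactone core
Product: 32 (3S,3aR,4S,6Z,10Z,11aR)-10-[(tert-butyldiphenylsilyloxy)methyl]-4-hydroxy-3,6-dimethyl-3a,4,5,8,9,11a-hexahydro-3H-cyclodeca[b]furan-2-one
Conditions: PPTS (0.3 equiv), MeOH/CH2Cl2, 0 °C → rt
Reagents that add atoms: none
Why: Acid-catalysed methanolysis of the secondary triethylsilyl ether, which is far more labile than the primary TBDPS ether, under base-free conditions in which the lactone should not migrate to O8.

Step 19
Reactants: 33 (tert-butyldimethylsilyloxy)acetaldehyde; 34 ethyl 2-(triphenylphosphoranylidene)propanoate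
Product: 35 ethyl (2E)-4-(tert-butyldimethylsilyloxy)-2-methylbut-2-enoate
Conditions: CH2Cl2, rt
Reagents that add atoms: none
Why: Wittig olefination with a stabilised α-methyl ylide, which should give the trisubstituted (E)-enoate.

Step 20
Reactants: 35 ethyl (2E)-4-(tert-butyldimethylsilyloxy)-2-methylbut-2-enoate
Product: 36 (2E)-4-(tert-butyldimethylsilyloxy)-2-methylbut-2-enoic acid
Conditions: LiOH·H2O, THF/MeOH/H2O, rt; 1 M HCl to pH 4 at 0 °C
Reagents that add atoms: lithium hydroxide, [Li+].[OH-]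
Why: Saponification of the ethyl ester, which the primary TBS ether should tolerate together with the brief, cold acidification.

Step 21
Reactants: 32 C8 alcohol of the lactone core; 36 (2E)-4-(tert-butyldimethylsilyloxy)-2-methylbut-2-enoic acid
Product: 38 8-O-[(2E)-4-(tert-butyldimethylsilyloxy)-2-methylbut-2-enoyl] ester of 32, via mixed anhydride 37 (not isolated)
Conditions: 36 (2 equiv), 2,4,6-trichlorobenzoyl chloride, Et3N, toluene, rt; then 32, DMAP, toluene, rt
Reagents that add atoms: none
Why: Yamaguchi esterification, in which the mixed anhydride passes the tigloyl-type acyl group through an acylpyridinium to the hindered C8 alcohol with retention at C8, since the C8–O bond is not broken.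

Step 22
Reactants: 38 bis-silyl ether ester
Product: 39 (3S,3aR,4S,6Z,10Z,11aR)-10-(hydroxymethyl)-3,6-dimethyl-2-oxo-3a,4,5,8,9,11a-hexahydro-3H-cyclodeca[b]furan-4-yl (2E)-4-hydroxy-2-methylbut-2-enoate (CNP0222998.2)
Conditions: HF·pyridine, pyridine, THF, 0 °C → rt
Reagents that add atoms: none
Why: Fluoride-mediated cleavage of both primary silyl ethers under buffered, non-basic conditions that should leave the lactone, the C8 ester and both ring olefins untouched.

**Compound list**

1 | 4-methyl-5,6-dihydro-2H-pyran-2-one | CC1=CC(=O)OCC1 | starting material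
2 | 4-methyl-5,6-dihydro-2H-pyran-2-ol (lactol, anomer mixture) | CC1=CC(O)OCC1 | intermediate
3 | (2Z)-5-hydroxy-3-methylpent-2-enal, open-chain form of 2 (not isolated) | OCC/C(C)=C\C=O | intermediate
4 | (3Z)-3-methylhexa-3,5-dien-1-ol | OCC/C(C)=C\C=C | intermediate
5 | tert-butyl-dimethyl-[(3Z)-3-methylhexa-3,5-dienoxy]silane | CC(C)(C)[Si](C)(C)OCC/C(C)=C\C=C | intermediate
6 | 9-[(3Z)-6-(tert-butyldimethylsilyloxy)-4-methylhex-3-enyl]-9-borabicyclo[3.3.1]nonane (not isolated) | CC(C)(C)[Si](C)(C)OCC/C(C)=C\CCB1C2CCCC1CCC2 | intermediate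
7 | (3Z)-6-(tert-butyldimethylsilyloxy)-4-methylhex-3-en-1-ol | CC(C)(C)[Si](C)(C)OCC/C(C)=C\CCO | intermediate
8 | (3Z)-6-bromo-1-(tert-butyldimethylsilyloxy)-3-methylhex-3-ene | CC(C)(C)[Si](C)(C)OCC/C(C)=C\CCBr | intermediate
9 | propargyl alcohol | C#CCO | starting material
10 | [(3Z)-6-(tert-butyldimethylsilyloxy)-4-methylhex-3-enyl]magnesium bromide (not isolated) | CC(C)(C)[Si](C)(C)OCC/C(C)=C\CC[Mg]Br | intermediate
11 | bromomagnesium prop-2-yn-1-olate (not isolated) | C#CCO[Mg]Br | intermediate
12 | cyclic alkenylmagnesium alkoxide, 4-substituted 2,5-dihydro-1,2-oxamagnesole with Mg on C5 and O15 (not isolated) | CC(C)(C)[Si](C)(C)OCC/C(C)=C\CCC1=C[Mg]OC1 | intermediate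
13 | (2Z,5Z)-8-(tert-butyldimethylsilyloxy)-2-(iodomethylidene)-6-methyloct-5-en-1-ol (iodine cis to CH2OH) | CC(C)(C)[Si](C)(C)OCC/C(C)=C\CC/C(CO)=C/I | intermediate
14 | tert-butyldiphenylsilyl ether of 13 | CC(C)(C)[Si](C)(C)OCC/C(C)=C\CC/C(CO[Si](c1ccccc1)(c1ccccc1)C(C)(C)C)=C/I | intermediate
15 | (3Z,7Z)-7-[(tert-butyldiphenylsilyloxy)methyl]-8-iodo-3-methylocta-3,7-dien-1-ol | OCC/C(C)=C\CC/C(CO[Si](c1ccccc1)(c1ccccc1)C(C)(C)C)=C/I | intermediate
16 | (3Z,7Z)-7-[(tert-butyldiphenylsilyloxy)methyl]-8-iodo-3-methylocta-3,7-dienal | O=CC/C(C)=C\CC/C(CO[Si](c1ccccc1)(c1ccccc1)C(C)(C)C)=C/I | intermediate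
17 | (S)-methylsuccinic acid | OC(=O)[C@@H](C)CC(O)=O | starting material
18 | (S)-methylsuccinic anhydride, (3S)-3-methyloxolane-2,5-dione | O=C1[C@@H](C)CC(=O)O1 | intermediate
19 | (R)-4-benzyloxazolidin-2-one | O=C1N[C@H](Cc2ccccc2)CO1 | starting material
20 | lithium salt of 19 (not isolated) | [Li]N1[C@H](Cc2ccccc2)COC1=O | intermediate
21 | (2S)-4-[(4R)-4-benzyl-2-oxo-1,3-oxazolidin-3-yl]-2-methyl-4-oxobutanoic acid | OC(=O)[C@@H](C)CC(=O)N1[C@H](Cc2ccccc2)COC1=O | intermediate
22 | methyl (2S)-4-[(4R)-4-benzyl-2-oxo-1,3-oxazolidin-3-yl]-2-methyl-4-oxobutanoate | COC(=O)[C@@H](C)CC(=O)N1[C@H](Cc2ccccc2)COC1=O | intermediate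
23 | (Z)-dibutylboron enolate of 22 (not isolated) | COC(=O)[C@@H](C)/C=C(\OB(CCCC)CCCC)N1[C@H](Cc2ccccc2)COC1=O | intermediate
24 | dibutylboron aldolate of 25 (not isolated) | COC(=O)[C@@H](C)[C@@H](C(=O)N1[C@H](Cc2ccccc2)COC1=O)[C@@H](OB(CCCC)CCCC)C/C(C)=C\CC/C(CO[Si](c1ccccc1)(c1ccccc1)C(C)(C)C)=C/I | intermediate
25 | methyl (2S,3R,4S,6Z,10Z)-3-[(4R)-4-benzyl-2-oxo-1,3-oxazolidine-3-carbonyl]-10-[(tert-butyldiphenylsilyloxy)methyl]-4-hydroxy-11-iodo-2,6-dimethylundeca-6,10-dienoate | COC(=O)[C@@H](C)[C@@H](C(=O)N1[C@H](Cc2ccccc2)COC1=O)[C@@H](O)C/C(C)=C\CC/C(CO[Si](c1ccccc1)(c1ccccc1)C(C)(C)C)=C/I | intermediate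
26 | 4-O-triethylsilyl ether of 25 | COC(=O)[C@@H](C)[C@@H](C(=O)N1[C@H](Cc2ccccc2)COC1=O)[C@@H](O[Si](CC)(CC)CC)C/C(C)=C\CC/C(CO[Si](c1ccccc1)(c1ccccc1)C(C)(C)C)=C/I | intermediate
27 | methyl (2S,3R,4S,6Z,10Z)-10-[(tert-butyldiphenylsilyloxy)methyl]-3-(ethylsulfanylcarbonyl)-11-iodo-2,6-dimethyl-4-(triethylsilyloxy)undeca-6,10-dienoate | COC(=O)[C@@H](C)[C@@H](C(=O)SCC)[C@@H](O[Si](CC)(CC)CC)C/C(C)=C\CC/C(CO[Si](c1ccccc1)(c1ccccc1)C(C)(C)C)=C/I | intermediate
28 | methyl (2S,3R,4S,6Z,10Z)-10-[(tert-butyldiphenylsilyloxy)methyl]-3-formyl-11-iodo-2,6-dimethyl-4-(triethylsilyloxy)undeca-6,10-dienoate (key-step precursor) | COC(=O)[C@@H](C)[C@@H](C=O)[C@@H](O[Si](CC)(CC)CC)C/C(C)=C\CC/C(CO[Si](c1ccccc1)(c1ccccc1)C(C)(C)C)=C/I | intermediate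
29 | C5 alkenylchromium(III) dichloride derived from 28 (not isolated) | COC(=O)[C@@H](C)[C@@H](C=O)[C@@H](O[Si](CC)(CC)CC)C/C(C)=C\CC/C(CO[Si](c1ccccc1)(c1ccccc1)C(C)(C)C)=C/[Cr](Cl)Cl | intermediate
30 | ten-membered-ring C6 chromium(III) alkoxide with the C12 methyl ester still open, 6R (not isolated) | C/C1=C/CC/C(CO[Si](c2ccccc2)(c2ccccc2)C(C)(C)C)=C/[C@@H](O[Cr](Cl)Cl)[C@H]([C@H](C)C(=O)OC)[C@@H](O[Si](CC)(CC)CC)C1 | intermediate
31 | (3S,3aS,4S,6Z,10Z,11aR)-10-[(tert-butyldiphenylsilyloxy)methyl]-3,6-dimethyl-4-(triethylsilyloxy)-3a,4,5,8,9,11a-hexahydro-3H-cyclodeca[b]furan-2-one (key-step product; H6 anti to H7) | C/C1=C/CC/C(CO[Si](c3ccccc3)(c3ccccc3)C(C)(C)C)=C/[C@H]2OC(=O)[C@@H](C)[C@@H]2[C@@H](O[Si](CC)(CC)CC)C1 | intermediate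
32 | (3S,3aR,4S,6Z,10Z,11aR)-10-[(tert-butyldiphenylsilyloxy)methyl]-4-hydroxy-3,6-dimethyl-3a,4,5,8,9,11a-hexahydro-3H-cyclodeca[b]furan-2-one | C/C1=C/CC/C(CO[Si](c3ccccc3)(c3ccccc3)C(C)(C)C)=C/[C@H]2OC(=O)[C@@H](C)[C@@H]2[C@@H](O)C1 | intermediate
33 | (tert-butyldimethylsilyloxy)acetaldehyde | O=CCO[Si](C)(C)C(C)(C)C | starting material
34 | ethyl 2-(triphenylphosphoranylidene)propanoate | CCOC(=O)C(C)=P(c1ccccc1)(c1ccccc1)c1ccccc1 | starting material
35 | ethyl (2E)-4-(tert-butyldimethylsilyloxy)-2-methylbut-2-enoate | CCOC(=O)/C(C)=C/CO[Si](C)(C)C(C)(C)C | intermediate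
36 | (2E)-4-(tert-butyldimethylsilyloxy)-2-methylbut-2-enoic acid | OC(=O)/C(C)=C/CO[Si](C)(C)C(C)(C)C | intermediate
37 | mixed anhydride of 36 with 2,4,6-trichlorobenzoic acid (not isolated) | O=C(OC(=O)c1c(Cl)cc(Cl)cc1Cl)/C(C)=C/CO[Si](C)(C)C(C)(C)C | intermediate
38 | 8-O-[(2E)-4-(tert-butyldimethylsilyloxy)-2-methylbut-2-enoyl] ester of 32 | C/C1=C/CC/C(CO[Si](c3ccccc3)(c3ccccc3)C(C)(C)C)=C/[C@H]2OC(=O)[C@@H](C)[C@@H]2[C@@H](OC(=O)/C(C)=C/CO[Si](C)(C)C(C)(C)C)C1 | intermediate
39 | (3S,3aR,4S,6Z,10Z,11aR)-10-(hydroxymethyl)-3,6-dimethyl-2-oxo-3a,4,5,8,9,11a-hexahydro-3H-cyclodeca[b]furan-4-yl (2E)-4-hydroxy-2-methylbut-2-enoate, CNP0222998.2 | C/C1=C/CC/C(CO)=C/[C@H]2OC(=O)[C@@H](C)[C@@H]2[C@@H](OC(=O)/C(C)=C/CO)C1 | target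

**Step count and risks**

Total steps: 22. Longest linear sequence: 17 (steps 1–9, 13–18, 21, 22).

Steps most likely to fail:

1. Step 17 (key step). The alkenylchromium species may add to the wrong face of the aldehyde in the ring-closing transition state, giving the C6 epimer, and intermolecular coupling may compete with ring closure. Fallback, setting out from 28 and coming back at 31: if the cyclisation delivers mainly the C6 epimer, it is collected as the cis-fused C6-epimeric lactone F1. This is saponified (LiOH, THF/H2O, 0 °C; acidified only to pH 5 in the cold) to the ring-opened C6 hydroxy C12 acid F2. F2 is closed under Mitsunobu conditions (PPh3, DIAD, toluene, 0 °C), where the carboxylate should displace the activated allylic C6 oxygen with inversion and give the trans-fused lactone 31.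

2. Step 13. Once the boron is removed, the C8 hydroxyl may add to the C12 methyl ester with loss of methanol (a γ-lactone that removes O8 from the route); the β,γ-unsaturated aldehyde may also be lost by migration of its olefin into conjugation. Fallback, setting out from 21 (with 16) and coming back at 26: the acid is esterified with tert-butyl 2,2,2-trichloroacetimidate (cat. BF3·OEt2, CH2Cl2/cyclohexane) to the tert-butyl ester imide F3, whose ester is too hindered for attack by the C8 hydroxyl. The same boron aldol with 16 should give the tert-butyl aldol adduct F4, and TESOTf/2,6-lutidine gives its triethylsilyl ether F5. TMSOTf/2,6-lutidine (CH2Cl2, 0 °C, aqueous work-up) then cleaves only the tert-butyl ester to the C12 carboxylic acid F6, and TMSCHN2 gives 26.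

3. Step 16. Hydride may be delivered to the C12 methyl ester in competition with the thioester, or reduction may run past the aldehyde stage to the C6 alcohol, which would lactonise. Fallback, setting out from 26 and coming back at 28: the imide is cleaved with LiOH/H2O2 (THF/H2O, 0 °C) to the C6 carboxylic acid F7. This is converted with 1-chloro-N,N,2-trimethylprop-1-en-1-amine (CH2Cl2, 0 °C, neutral) into the acid chloride F8. F8 is reduced with LiAlH(OtBu)3 (THF, −78 °C), a hydride that stops at the aldehyde and does not attack methyl esters, to give 28.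

**Further compounds**

F1 | step 17 | C6 epimer of 31, cis-fused lactone (H6 syn to H7) | C/C1=C/CC/C(CO[Si](c3ccccc3)(c3ccccc3)C(C)(C)C)=C/[C@@H]2OC(=O)[C@@H](C)[C@@H]2[C@@H](O[Si](CC)(CC)CC)C1
F2 | step 17 | ring-opened hydroxy acid of F1 (6S hydroxyl, C12 carboxylic acid) | C/C1=C/CC/C(CO[Si](c2ccccc2)(c2ccccc2)C(C)(C)C)=C/[C@H](O)[C@H]([C@H](C)C(O)=O)[C@@H](O[Si](CC)(CC)CC)C1
F3 | step 13 | tert-butyl (2S)-4-[(4R)-4-benzyl-2-oxo-1,3-oxazolidin-3-yl]-2-methyl-4-oxobutanoate | CC(C)(C)OC(=O)[C@@H](C)CC(=O)N1[C@H](Cc2ccccc2)COC1=O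
F4 | step 13 | tert-butyl ester analogue of aldol adduct 25 | CC(C)(C)OC(=O)[C@@H](C)[C@@H](C(=O)N1[C@H](Cc2ccccc2)COC1=O)[C@@H](O)C/C(C)=C\CC/C(CO[Si](c1ccccc1)(c1ccccc1)C(C)(C)C)=C/I
F5 | step 13 | tert-butyl ester analogue of silyl ether 26 | CC(C)(C)OC(=O)[C@@H](C)[C@@H](C(=O)N1[C@H](Cc2ccccc2)COC1=O)[C@@H](O[Si](CC)(CC)CC)C/C(C)=C\CC/C(CO[Si](c1ccccc1)(c1ccccc1)C(C)(C)C)=C/I
F6 | step 13 | C12 carboxylic acid corresponding to 26 | OC(=O)[C@@H](C)[C@@H](C(=O)N1[C@H](Cc2ccccc2)COC1=O)[C@@H](O[Si](CC)(CC)CC)C/C(C)=C\CC/C(CO[Si](c1ccccc1)(c1ccccc1)C(C)(C)C)=C/I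
F7 | step 16 | C6 carboxylic acid from 26 (imide replaced by CO2H, C12 methyl ester kept) | COC(=O)[C@@H](C)[C@@H](C(O)=O)[C@@H](O[Si](CC)(CC)CC)C/C(C)=C\CC/C(CO[Si](c1ccccc1)(c1ccccc1)C(C)(C)C)=C/I
F8 | step 16 | C6 acid chloride of F7 | COC(=O)[C@@H](C)[C@@H](C(Cl)=O)[C@@H](O[Si](CC)(CC)CC)C/C(C)=C\CC/C(CO[Si](c1ccccc1)(c1ccccc1)C(C)(C)C)=C/I
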